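**The unit.** I took the decade as my unit: a tenfold fall in the fraction of the charge still present as substrate. Logarithms turn a first-order decay into a straight line, so decades add up with time.

**The decision.** The next flask was to hold a higher charge at the same loading. I had to decide whether to leave the loading alone and stop at 5.0 min. My test was a twofold fall in the substrate, which is 0.301 decade.

| setting | amber | violet | flask |
|---|---|---|---|
| substrate | 1.5 M | 2.2 M | 3.0 M |
| catalyst | 0.2 mol% | 0.2 mol% | 0.2 mol% |
| remark | run made earlier | run made earlier |  |
| time |  |  | 5.0 min |

| run | time / min | target / % | substrate / % |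
|---|---|---|---|
| amber | 0.417 | 2 | 97 |
| amber | 1.33 | 13 | 90 |
| amber | 2.50 | 18 | 81 |
| amber | 4.00 | 27 | 71 |
| amber | 5.00 | 33 | 64 |
| violet | 0.417 | 6 | 94 |
| violet | 0.833 | 6 | 87 |
| violet | 1.33 | 15 | 84 |
| violet | 2.50 | 28 | 69 |
| violet | 5.00 | 45 | 52 |

(standard deviation of a reading: 1.5 percentage points)

- on the list of suspects stand: substrate + catalyst -> catalyst + target; substrate -> side product; target + catalyst <-> isomer of the product + catalyst

* amount of target in percent of the substrate charged, at 15 s, 80 s and 5.0 min

**The reckoning.** At one loading the catalyst concentration rises with the charge, so I treated the decay as pseudo-first-order and divided by the charge. The amber run read 64 % substrate at 5.00 min from a charge of 1.5 M, which gave 4.31 × 10⁻⁴ L mol⁻¹ s⁻¹. I called this the decade rate: decades of substrate lost per second for each mole per litre of charge. For the violet run it gave 52.0 % left at 5.00 min, and the reading was 52 %. For the flask it gave 0.388 decade, so 41.0 % left. That loss was more than my test asked, so I kept the flask at 0.2 mol% and kept the stop.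

**The forecast.** The forecast gave target 4.1 %, 20 % and 56 %, on the ground that “the rate therefore scales with catalyst concentration”. My reckoning spoke of substrate, the forecast of target.

**The result.** The flask gave target 4.29 %, 20.2 % and 51.5 %.

    substrate + catalyst → catalyst + target (k = 0.490 L mol⁻¹ s⁻¹)
    substrate → side product (k = 9.80 × 10⁻⁵ s⁻¹)
    target + catalyst ⇌ isomer of the product + catalyst, rate k3*[catalyst]*[target] forward; the back reaction follows from the equilibrium constant (K = 0.660, k = 0.130 L mol⁻¹ s⁻¹)

**The course.** The flask fell to 40 % substrate by 5.00 min, which is 0.398 decade against my 0.388. With catalyst at 100 % of its charge at 2.50 min, the flask made target 10.3 times faster than it used it up at 1.95 min, and 3.62 times faster at 5.00 min, when isomer of the product stood at 6.37 %. For 50.0 min the decade rate gave 0.0132 % substrate in the flask. The flask then held substrate 0.0110 %, target 58.6 % and isomer of the product 38.2 %.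

(The earlier runs and the new flask stem from a simulated flask with constants of no real substance; scatter was added.)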